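**Retrosynthetic overview**

- The plan rests on the near-symmetry of the oxolane core (O1, C2, C3, C4, C5). C3 carries the carbinol carbon Ca with ring A, and C4, trans to it, carries the benzylic CH2 (Cb) with ring B. Rings A and B are the same 4-hydroxy-3-methoxyphenyl group, so without the Ca hydroxyl a twofold axis through O1 and the midpoint of C3–C4 would exchange the two arms.
- Target ⇐ loss of two silyl groups ⇐ removal of one hydroxyl from the C2-symmetric (R,R)-diol, whose two carbinols are homotopic ⇐ catalyst-controlled reduction of both ketones of the (3R,4R)-3,4-diaroyloxolane.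
- Diaroyloxolane ⇐ aryl–Ca and aryl–Cb bonds made together from the (3R,4R)-oxolane-3,4-bis(N-methoxy-N-methylcarboxamide) and two equivalents of (3-methoxy-4-triisopropylsilyloxyphenyl)lithium, itself from 4-bromo-2-methoxyphenol.
- Bis-amide ⇐ resolved trans-oxolane-3,4-dicarboxylic acid ⇐ epimerisation and saponification of the cis-diester ⇐ hydrogenation of diethyl furan-3,4-dicarboxylate.
- Ring order: the oxolane comes first, by saturating the furan of the starting material. No ring is closed afterwards; rings A and B are bought as the bromophenol and joined on in one operation.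

Key step: step 7

Remark on the chemistry (assumption): which enantiomer of 1-phenylethylamine gives the less soluble salt with the (3R,4R)-diacid, and whether that salt is the 1:2 or the 1:1 salt, can only be settled by experiment. The route is written for the amine enantiomer that gives this less soluble salt, and for the 1:2 ratio.

**Route**

Step 1
Reactants: 1 diethyl furan-3,4-dicarboxylate
Product: 2 diethyl cis-oxolane-3,4-dicarboxylate (meso; 3R,4S)
Conditions: H2 (5 atm), 5% Rh/Al2O3, EtOH, 50 °C
Reagents that add atoms: none
Why: Heterogeneous catalytic hydrogenation of the electron-poor furan ring, with hydrogen delivered from the catalyst face, should give mainly the cis (meso) diester without hydrogenolysis of the esters or ring C–O bonds; the relative configuration set here is not carried forward, because step 2 equilibrates it.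

Step 2
Reactants: 2 diethyl cis-oxolane-3,4-dicarboxylate
Product: 4 racemic trans-oxolane-3,4-dicarboxylic acid, via racemic trans-diester 3 (not isolated)
Conditions: NaOEt (0.3 equiv), EtOH, reflux; then 2 M NaOH (aq), reflux; HCl to pH 1; crystallise
Reagents that add atoms: sodium hydroxide, [Na+].[OH-]
Why: Base-mediated epimerisation through the ester enolates should move the cis-diester to the thermodynamically preferred trans-diester, in which the vicinal ester groups lie on opposite faces, and saponification then fixes this as the dicarboxylate, which no longer epimerises; ring opening by β-elimination is not expected, because the ring C–O bond lies near the nodal plane of the exocyclic enolate (the reverse of a 5-endo-trig closure).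

Step 3
Reactants: 4 racemic trans-oxolane-3,4-dicarboxylic acid; 5 1-phenylethylamine, where the amine enantiomer is chosen to crystallise the salt of the (3R,4R)-diacid
Product: 6 bis(1-phenylethylammonium) (3R,4R)-oxolane-3,4-dicarboxylate
Conditions: 5 (2.0 equiv), EtOH/H2O, reflux → 5 °C; recrystallise to constant rotation
Reagents that add atoms: 1-phenylethylamine (5), CC(N)c1ccccc1
Why: Classical resolution by diastereomeric salt formation: the salts of the (3R,4R)- and (3S,4S)-acids with one enantiomer of the amine differ in solubility, so fractional crystallisation selects, and does not create, the C3 and C4 configuration; the absolute configuration is to be secured by X-ray analysis of the salt and the enantiomeric purity by chiral HPLC of the bis-amide from step 5.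

Step 4
Reactants: 6 bis(1-phenylethylammonium) (3R,4R)-oxolane-3,4-dicarboxylate
Product: 7 (3R,4R)-oxolane-3,4-dicarboxylic acid
Conditions: sulfonic acid cation-exchange resin (H+ form), H2O, rt; evaporate the eluate
Reagents that add atoms: none
Why: Cation exchange retains the ammonium ion on the resin and releases the very water-soluble free diacid without extraction or heating, so neither stereocentre is touched.

Step 5
Reactants: 7 (3R,4R)-oxolane-3,4-dicarboxylic acid; 8 N,O-dimethylhydroxylamine hydrochloride
Product: 10 (3R,4R)-N,N'-dimethoxy-N,N'-dimethyloxolane-3,4-dicarboxamide, via bis(acylimidazole) 9 (not isolated)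
Conditions: 1,1'-carbonyldiimidazole (2.2 equiv), CH2Cl2, 0 °C → rt; then 8 (2.6 equiv), rt
Reagents that add atoms: N,O-dimethylhydroxylamine hydrochloride (8), CNOC.Cl
Why: Amide formation through the acylimidazole (carbonyldiimidazole activation), in which the imidazole set free liberates the hydroxylamine from its salt, so no strong base is present to epimerise C3 or C4; the trans-diacid cannot divert to a cyclic anhydride, because that would be a trans-fused bicyclo[3.3.0] ring.

Step 6
Reactants: 11 4-bromo-2-methoxyphenol
Product: 12 (4-bromo-2-methoxyphenoxy)triisopropylsilane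
Conditions: TIPSCl (1.1 equiv), imidazole (2.2 equiv), DMF, rt
Reagents that add atoms: chlorotriisopropylsilane (TIPSCl), CC(C)[Si](Cl)(C(C)C)C(C)C
Why: Imidazole-promoted silylation of the phenol masks the acidic OH for the organolithium step; the bulky silyl ether sits para to the future lithium site and so cannot migrate to carbon.

Step 7
Reactants: 10 (3R,4R)-N,N'-dimethoxy-N,N'-dimethyloxolane-3,4-dicarboxamide; 12 (4-bromo-2-methoxyphenoxy)triisopropylsilane
Product: 15 (3R,4R)-3,4-bis(3-methoxy-4-triisopropylsilyloxybenzoyl)oxolane, via aryllithium 13 (not isolated), via dilithium bis(hemiaminal) adduct 14 (not isolated)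
Conditions: 12 (2.4 equiv), n-BuLi (2.3 equiv), THF, −78 °C; then 10 (1.0 equiv), −78 → −30 °C; cold 1 M HCl
Reagents that add atoms: none
Why: Bromine–lithium exchange on 12 gives aryllithium 13, which adds once to each amide carbonyl of 10; each adduct is held as a five-membered lithium chelate between the alkoxide oxygen and the N-methoxy oxygen (14) and collapses to the ketone only in the cold acid quench, when no aryllithium is left. The closest known reaction type is the Weinreb ketone synthesis, run here in two directions at once on a C2-symmetric bis(N-methoxy-N-methylamide), a substrate class on which double aryllithium addition is established. No ring is closed and no stereocentre is created: the step forms the aryl–Ca and aryl–Cb bonds and carries the trans (3R,4R) configuration through unchanged. The selectivity needed is one aryl group per carbonyl, secured by the stability of the chelate at low temperature, together with retention at C3 and C4, secured by the low basicity of the aryllithium at −78 °C, the absence of an acidic α-hydrogen in adduct 14 and the cold acidic work-up. Because the C2 axis makes the two amides equivalent, no site selectivity is required, and a single accidental epimerisation would give a separable cis diastereomer, not the enantiomer. The trans arrangement also keeps the first-formed alkoxide from attacking the neighbouring amide, since that would close a trans-fused bicyclo[3.3.0] ring.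

Step 8
Reactants: 15 (3R,4R)-3,4-bis(3-methoxy-4-triisopropylsilyloxybenzoyl)oxolane
Product: 16 (R,R)-[(3R,4R)-oxolane-3,4-diyl]bis[(3-methoxy-4-triisopropylsilyloxyphenyl)methanol]
Conditions: (3aS)-1-methyl-3,3-diphenyltetrahydro-1H,3H-pyrrolo[1,2-c][1,3,2]oxazaborole (0.4 equiv), BH3·SMe2 (2.2 equiv), THF, −20 °C, slow addition of 15; MeOH
Reagents that add atoms: none
Why: Corey–Bakshi–Shibata reduction: each ketone should bind to the ring boron of the oxazaborolidine with the aryl group as the large substituent, and the nitrogen-bound borane should deliver hydride to the Si face, setting both new carbinol centres as R under catalyst control, by analogy with the reduction of acetophenone to (R)-1-phenylethanol by the same (S)-catalyst; the two ketones are homotopic, 1,4-diaryl-1,4-diketones are an established substrate class for this double reduction, and the non-basic conditions leave C3, C4 and the silyl ethers untouched.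

Step 9
Reactants: 16 (R,R)-[(3R,4R)-oxolane-3,4-diyl]bis[(3-methoxy-4-triisopropylsilyloxyphenyl)methanol]
Product: 17 O-phenyl mono-thionocarbonate of 16 (one carbinol as OC(=S)OPh, the other free)
Conditions: PhOC(S)Cl (1.0 equiv, slow addition), pyridine, DMAP (cat.), CH2Cl2, −20 → 0 °C; recovered 16 resubmitted
Reagents that add atoms: O-phenyl chlorothionoformate, S=C(Cl)Oc1ccccc1
Why: O-Thioacylation of a secondary alcohol (first stage of the Barton–McCombie deoxygenation) with the chloride as limiting reagent: the C2 axis exchanges the two hydroxyls, so acylation of either gives the same mono-ester, and the trans-disposed arms cannot be bridged by a five-membered ether ring, which protects the activated benzylic position from intramolecular displacement.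

Step 10
Reactants: 17 O-phenyl mono-thionocarbonate of 16
Product: 18 (R)-[(3R,4R)-4-(3-methoxy-4-triisopropylsilyloxybenzyl)oxolan-3-yl](3-methoxy-4-triisopropylsilyloxyphenyl)methanol
Conditions: Bu3SnH (1.5 equiv), Et3B (cat.), air, toluene, rt
Reagents that add atoms: none
Why: Barton–McCombie radical deoxygenation: the tributylstannyl radical adds to the thiocarbonyl sulfur, the benzylic C–O bond breaks by β-scission to a stabilised benzylic radical and this abstracts hydrogen from Bu3SnH, so that carbinol carbon becomes the CH2 of the ring B arm (its configuration is given up on purpose), while Ca, C3, C4, the free hydroxyl and the silyl ethers are not involved; initiation at room temperature avoids heating the ionisable benzylic thionocarbonate.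

Step 11
Reactants: 18 (R)-[(3R,4R)-4-(3-methoxy-4-triisopropylsilyloxybenzyl)oxolan-3-yl](3-methoxy-4-triisopropylsilyloxyphenyl)methanol
Product: 19 4-[(R)-hydroxy{(3R,4R)-4-[(4-hydroxy-3-methoxyphenyl)methyl]oxolan-3-yl}methyl]-2-methoxyphenol (CNP0234428.1)
Conditions: TBAF (2.5 equiv), AcOH (2.5 equiv), THF, 0 °C → rt; aq. NH4Cl
Reagents that add atoms: none
Why: Fluoride-mediated cleavage of the two aryl silyl ethers (driven by the Si–F bond), buffered with acetic acid so that the phenoxides are protonated at once and the para-hydroxybenzylic alcohol at Ca is not ionised to a quinone methide, which would erode its configuration.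

**Compound list**

1 | diethyl furan-3,4-dicarboxylate | CCOC(=O)c1cocc1C(=O)OCC | starting material
2 | diethyl cis-oxolane-3,4-dicarboxylate (meso; 3R,4S) | CCOC(=O)[C@H]1COC[C@H]1C(=O)OCC | intermediate
3 | diethyl trans-oxolane-3,4-dicarboxylate, racemate (both enantiomers written) | CCOC(=O)[C@H]1COC[C@@H]1C(=O)OCC.CCOC(=O)[C@@H]1COC[C@H]1C(=O)OCC | intermediate (not isolated)
4 | trans-oxolane-3,4-dicarboxylic acid, racemate (both enantiomers written) | OC(=O)[C@H]1COC[C@@H]1C(=O)O.OC(=O)[C@@H]1COC[C@H]1C(=O)O | intermediate
5 | 1-phenylethylamine (one enantiomer; configuration of the amine, free or in salt 6, not encoded in the SMILES) | CC(N)c1ccccc1 | starting material (resolving agent)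
6 | bis(1-phenylethylammonium) (3R,4R)-oxolane-3,4-dicarboxylate | [O-]C(=O)[C@H]1COC[C@@H]1C(=O)[O-].CC([NH3+])c1ccccc1.CC([NH3+])c1ccccc1 | intermediate
7 | (3R,4R)-oxolane-3,4-dicarboxylic acid | OC(=O)[C@H]1COC[C@@H]1C(=O)O | intermediate
8 | N,O-dimethylhydroxylamine hydrochloride | CNOC.Cl | starting material
9 | (3R,4R)-3,4-bis(imidazol-1-ylcarbonyl)oxolane | O=C([C@H]1COC[C@@H]1C(=O)n1ccnc1)n1ccnc1 | intermediate (not isolated)
10 | (3R,4R)-N,N'-dimethoxy-N,N'-dimethyloxolane-3,4-dicarboxamide | CON(C)C(=O)[C@H]1COC[C@@H]1C(=O)N(C)OC | intermediate
11 | 4-bromo-2-methoxyphenol | COc1cc(Br)ccc1O | starting material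
12 | (4-bromo-2-methoxyphenoxy)triisopropylsilane | COc1cc(Br)ccc1O[Si](C(C)C)(C(C)C)C(C)C | intermediate
13 | (3-methoxy-4-triisopropylsilyloxyphenyl)lithium | [Li]c1ccc(O[Si](C(C)C)(C(C)C)C(C)C)c(OC)c1 | intermediate (not isolated)
14 | dilithium bis(hemiaminal alkoxide) from 10 and two 13 (configuration at the two hemiaminal carbons undefined) | COc1cc(C(O[Li])(N(C)OC)[C@H]2COC[C@@H]2C(O[Li])(N(C)OC)c2ccc(O[Si](C(C)C)(C(C)C)C(C)C)c(OC)c2)ccc1O[Si](C(C)C)(C(C)C)C(C)C | intermediate (not isolated)
15 | (3R,4R)-3,4-bis(3-methoxy-4-triisopropylsilyloxybenzoyl)oxolane | COc1cc(C(=O)[C@H]2COC[C@@H]2C(=O)c2ccc(O[Si](C(C)C)(C(C)C)C(C)C)c(OC)c2)ccc1O[Si](C(C)C)(C(C)C)C(C)C | intermediate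
16 | (R,R)-[(3R,4R)-oxolane-3,4-diyl]bis[(3-methoxy-4-triisopropylsilyloxyphenyl)methanol] | COc1cc([C@H](O)[C@H]2COC[C@@H]2[C@@H](O)c2ccc(O[Si](C(C)C)(C(C)C)C(C)C)c(OC)c2)ccc1O[Si](C(C)C)(C(C)C)C(C)C | intermediate
17 | O-phenyl mono-thionocarbonate of 16 (thionocarbonate carbinol R, free carbinol R, ring 3R,4R) | COc1cc([C@H](OC(=S)Oc3ccccc3)[C@H]2COC[C@@H]2[C@@H](O)c2ccc(O[Si](C(C)C)(C(C)C)C(C)C)c(OC)c2)ccc1O[Si](C(C)C)(C(C)C)C(C)C | intermediate
18 | (R)-[(3R,4R)-4-(3-methoxy-4-triisopropylsilyloxybenzyl)oxolan-3-yl](3-methoxy-4-triisopropylsilyloxyphenyl)methanol | COc1cc(C[C@H]2COC[C@@H]2[C@@H](O)c2ccc(O[Si](C(C)C)(C(C)C)C(C)C)c(OC)c2)ccc1O[Si](C(C)C)(C(C)C)C(C)C | intermediate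
19 | 4-[(R)-hydroxy{(3R,4R)-4-[(4-hydroxy-3-methoxyphenyl)methyl]oxolan-3-yl}methyl]-2-methoxyphenol | COc1cc(C[C@H]2COC[C@@H]2[C@@H](O)c2ccc(O)c(OC)c2)ccc1O | target

**Step count**

Total step count: 11. Longest linear sequence: 10 steps (steps 1–5 and 7–11, from 1 to 19); step 6 is a one-step branch.

**Steps most likely to fail**

Step 9 (mono-thionocarbonylation). Two processes may defeat it. The first is the statistics of two independent, identical hydroxyls: the reagent may run on to the second hydroxyl or leave both free. The second is ionisation of the electron-rich benzylic thionocarbonate with oxygen-to-sulfur migration before it is reduced. The fallback sets out from 16 and ties both hydroxyls into one thiocarbonyl unit, so that only one C–O bond can be cleaved. 1,1'-Thiocarbonyldiimidazole with DMAP in toluene at high dilution and 60 °C should give the seven-membered cyclic thionocarbonate of 16 F1 (the two carbinol oxygens joined through one C=S, a 1,3-dioxepane-2-thione ring trans-fused to the oxolane, all four stereocentres R). Under Bu3SnH/Et3B/air at room temperature the stannyl radical adds to sulfur and either of the two homotopic benzylic C–O bonds breaks; hydrogen transfer gives the O-carbinyl S-tributylstannyl thiocarbonate of the mono-deoxy alcohol F2. Aqueous KF in MeOH cleaves this and the fallback comes back to the route at 18. This is the cyclic-thionocarbonate form of the Barton–McCombie deoxygenation of diols; the seven-membered ring is a larger ring than the usual cases.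

Step 3 (resolution). Neither diastereomeric salt may crystallise selectively (oiling out, solid solutions, low enrichment). The fallback sets out from 2 and replaces crystallisation by chromatographic separation of a later, neutral compound. The NaOEt/EtOH epimerisation of step 2 is worked up before hydrolysis, so that the racemic trans-diester 3 is isolated. Direct aminolysis with 8 and i-PrMgCl in THF at −20 °C (ester to N-methoxy-N-methylamide through the magnesium amide) then gives racemic trans-N,N'-dimethoxy-N,N'-dimethyloxolane-3,4-dicarboxamide F3; base-induced epimerisation is harmless in the racemic series, since trans is the stable isomer. Preparative supercritical-fluid chromatography on an amylose tris(3,5-dimethylphenylcarbamate) phase separates the enantiomers, and the (3R,4R) enantiomer is 10, where the fallback comes back to the route. Its absolute configuration is to be assigned by X-ray analysis of a crystalline later compound.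

Step 8 (double ketone reduction). Facial selectivity may be poor at one or both carbonyls if the C3/C4 stereocentres oppose the catalyst, or if uncatalysed borane reduction and hydride delivery from the first-formed alkoxyborane compete. The fallback sets out from 15 and comes back at 16 by asymmetric transfer hydrogenation with RuCl(p-cymene)[(R,R)-N-tosyl-1,2-diphenylethane-1,2-diamine] in HCO2H/Et3N (5:2) at room temperature. Stereocontrol there rests on the attraction between the aryl ring of the ketone and the η6-arene of the catalyst, not on a size ranking of aryl against the branched ring carbon, and the (R,R)-ligand should give the (R)-carbinols. This fallback makes no new compound (F0).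

**Further compounds**

F1 | step 9 | seven-membered cyclic thionocarbonate of 16 (1,3-dioxepane-2-thione trans-fused to the oxolane, all stereocentres R) | COc1cc([C@@H]3OC(=S)O[C@@H](c5ccc(O[Si](C(C)C)(C(C)C)C(C)C)c(OC)c5)[C@H]4COC[C@H]34)ccc1O[Si](C(C)C)(C(C)C)C(C)C
F2 | step 9 | O-{(R)-[(3R,4R)-4-(3-methoxy-4-triisopropylsilyloxybenzyl)oxolan-3-yl](3-methoxy-4-triisopropylsilyloxyphenyl)methyl} S-(tributylstannyl) carbonothioate | COc1cc(C[C@H]2COC[C@@H]2[C@@H](OC(=O)S[Sn](CCCC)(CCCC)CCCC)c2ccc(O[Si](C(C)C)(C(C)C)C(C)C)c(OC)c2)ccc1O[Si](C(C)C)(C(C)C)C(C)C
F3 | step 3 | trans-N,N'-dimethoxy-N,N'-dimethyloxolane-3,4-dicarboxamide, racemate (both enantiomers written) | CON(C)C(=O)[C@H]1COC[C@@H]1C(=O)N(C)OC.CON(C)C(=O)[C@@H]1COC[C@H]1C(=O)N(C)OC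
F0 | step 8 | none | none
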